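**Retrosynthetic overview**

1. Feature: the only carbocycle is the cyclopentane C2–C3–C4–C5–C6 (carotenoid numbering). Its ring bond C2–C6 joins two carbons whose exocyclic carbons C1 (the Me2C(OH) carbon on C2) and C7 (the first polyene carbon, on C6) are cis, so C7 is read as a carboxyl carbon and C1 as the central carbon of an isopropenyl group.
2. Key disconnection C2–C6: Ireland–Claisen ring contraction of a nine-membered (Z)-alkenyl lactone, whose ketene acetal and ring alkene form a 1,5-diene. The bridge C3–C4–C5 enforces a boat and hence the cis relation; the C5 carbinol, already present, relays the absolute configuration.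
3. The lactone comes from (R)-linalool: its carbinol carbon becomes C5, the prenyl alkene becomes the (Z)-allylic alcohol (ozonolysis, Still–Gennari olefination, reduction), and the vinyl group becomes CH2CO2H. Ring closure is by Yamaguchi lactonization.
4. After the contraction the carboxyl adds to the isopropenyl group (γ-lactone, C1–O bond), the lactol is olefinated at C7, and the polyene is cut at C11=C12 and C11'=C12' into C15 + C10 + C15 Wittig partners.
5. Rings in order: nine-membered lactone (step 9), cyclopentane (step 10), temporary cis-fused γ-lactone (step 11, reopened in step 13).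

Key step: step 10

Assumption: pseudoionone is used as its (3E,5E) isomer, and Z isomers formed at new polyene double bonds in the phosphonium and Wittig steps are equilibrated thermally or removed by crystallization to give the all-E compounds, as is usual for carotenoids.

**Route**

Step 1
Reactants: 1 (R)-linalool, (3R)-3,7-dimethylocta-1,6-dien-3-ol
Product: 2 (3R)-3-(tert-butyldimethylsilyloxy)-3,7-dimethylocta-1,6-diene
Conditions: t-BuMe2SiOTf, 2,6-lutidine, CH2Cl2, 0 → 25 °C
Reagents that add atoms: tert-butyldimethylsilyl trifluoromethanesulfonate, CC(C)(C)[Si](C)(C)OS(=O)(=O)C(F)(F)F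
Why: Silyl ether formation on the hindered tertiary alcohol needs the silyl triflate with a non-nucleophilic pyridine base, and the carbinol configuration is not touched.

Step 2
Reactants: 2 (3R)-3-(tert-butyldimethylsilyloxy)-3,7-dimethylocta-1,6-diene
Product: 4 (4R)-4-(tert-butyldimethylsilyloxy)-4-methylhex-5-enal, via secondary ozonide 3 (not isolated)
Conditions: O3 (1 equiv, Sudan red 7B end point), CH2Cl2, −78 °C; then PPh3, −78 → 25 °C
Reagents that add atoms: ozone, [O-][O+]=O
Why: Ozonolysis with reductive work-up should be chemoselective, because the electron-rich trisubstituted alkene reacts with electrophilic ozone much faster than the monosubstituted vinyl group, which is deactivated and shielded by the adjacent silyloxy-bearing quaternary carbon, and the dye end point stops the addition at one equivalent.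

Step 3
Reactants: 4 (4R)-4-(tert-butyldimethylsilyloxy)-4-methylhex-5-enal; 5 methyl 2-[bis(2,2,2-trifluoroethoxy)phosphoryl]propanoate
Product: 7 methyl (2Z,6R)-6-(tert-butyldimethylsilyloxy)-2,6-dimethylocta-2,7-dienoate, via potassium phosphonate carbanion 6 (not isolated)
Conditions: KN(SiMe3)2, 18-crown-6, THF, −78 °C
Reagents that add atoms: none
Why: Still–Gennari olefination: the electron-poor bis(trifluoroethyl) phosphonate with a dissociated potassium counter-ion eliminates from the kinetic adduct faster than it equilibrates, so the (Z)-trisubstituted enoate should predominate.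

Step 4
Reactants: 7 methyl (2Z,6R)-6-(tert-butyldimethylsilyloxy)-2,6-dimethylocta-2,7-dienoate
Product: 8 (2Z,6R)-6-(tert-butyldimethylsilyloxy)-2,6-dimethylocta-2,7-dien-1-ol
Conditions: i-Bu2AlH (2.3 equiv), CH2Cl2, −78 °C; aq. potassium sodium tartrate
Reagents that add atoms: none
Why: 1,2-Reduction of the enoate by the aluminium hydride gives the allylic alcohol with the Z geometry retained.

Step 5
Reactants: 8 (2Z,6R)-6-(tert-butyldimethylsilyloxy)-2,6-dimethylocta-2,7-dien-1-ol
Product: 9 (2Z,6R)-6-(tert-butyldimethylsilyloxy)-2,6-dimethylocta-2,7-dien-1-yl acetate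
Conditions: Ac2O, pyridine, DMAP (cat.), CH2Cl2, 0 → 25 °C
Reagents that add atoms: acetic anhydride, CC(=O)OC(C)=O
Why: DMAP-catalysed acetylation masks the allylic alcohol, so that only the second primary alcohol, made next, is carried to the acid oxidation level.

Step 6
Reactants: 9 (2Z,6R)-6-(tert-butyldimethylsilyloxy)-2,6-dimethylocta-2,7-dien-1-yl acetate
Product: 11 (2Z,6R)-6-(tert-butyldimethylsilyloxy)-8-hydroxy-2,6-dimethyloct-2-en-1-yl acetate, via B-alkyl-9-BBN adduct 10 (not isolated)
Conditions: 9-BBN-H, THF, 0 → 40 °C; then NaBO3·4H2O, H2O, 25 °C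
Reagents that add atoms: sodium perborate tetrahydrate, [Na+].[O-]B1OO1.O.O.O.O
Why: Hydroboration–oxidation: the bulky borane adds boron to the terminal carbon of the monosubstituted alkene and ignores the trisubstituted alkene and the ester, and perborate oxidizes the C–B bond under conditions mild enough for the acetate.

Step 7
Reactants: 11 (2Z,6R)-6-(tert-butyldimethylsilyloxy)-8-hydroxy-2,6-dimethyloct-2-en-1-yl acetate
Product: 13 (3R,6Z)-8-acetoxy-3-(tert-butyldimethylsilyloxy)-3,7-dimethyloct-6-enoic acid, via aldehyde 12 (not isolated)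
Conditions: TEMPO (cat.), PhI(OAc)2 (2.5 equiv), MeCN/H2O, 25 °C
Reagents that add atoms: water, O
Why: Nitroxyl-catalysed oxidation in aqueous acetonitrile takes the primary alcohol through the aldehyde hydrate to the carboxylic acid without affecting the alkene, the acetate or the tertiary silyl ether.

Step 8
Reactants: 13 (3R,6Z)-8-acetoxy-3-(tert-butyldimethylsilyloxy)-3,7-dimethyloct-6-enoic acid
Product: 14 (3R,6Z)-3-(tert-butyldimethylsilyloxy)-8-hydroxy-3,7-dimethyloct-6-enoic acid
Conditions: LiOH·H2O (3 equiv), THF/H2O, 0 → 25 °C; then 1 M HCl to pH 4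
Reagents that add atoms: none
Why: Saponification removes the primary allylic acetate while the substrate is present as its carboxylate, which cannot lose the β-silyloxy group by elimination.

Step 9
Reactants: 14 (3R,6Z)-3-(tert-butyldimethylsilyloxy)-8-hydroxy-3,7-dimethyloct-6-enoic acid
Product: 16 (4R,7Z)-4-(tert-butyldimethylsilyloxy)-4,8-dimethyloxacyclonon-7-en-2-one, via mixed 2,4,6-trichlorobenzoic anhydride 15 (not isolated)
Conditions: 2,4,6-Cl3C6H2COCl, Et3N, THF, 25 °C; then slow addition to DMAP, PhMe, 80 °C (high dilution)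
Reagents that add atoms: none
Why: Yamaguchi macrolactonization: slow addition of the mixed anhydride to hot DMAP keeps the activated seco acid dilute, and the (Z)-alkene and the quaternary C4 pre-organize the chain for closure of the nine-membered ring.

Step 10
Reactants: 16 (4R,7Z)-4-(tert-butyldimethylsilyloxy)-4,8-dimethyloxacyclonon-7-en-2-one
Product: 19 (1R,2R,5R)-5-(tert-butyldimethylsilyloxy)-5-methyl-2-(prop-1-en-2-yl)cyclopentane-1-carboxylic acid (carboxyl, isopropenyl and methyl all cis), via trimethylsilyl ketene acetal 17 (not isolated), via trimethylsilyl ester 18 (not isolated)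
Conditions: Me3SiCl/Et3N (premixed, 3 equiv), then LiN(i-Pr)2 (1.3 equiv), THF, −78 °C (enolate trapped as formed); −78 → 25 °C, then 65 °C; H2O/THF, aq. NH4Cl
Reagents that add atoms: none
Why: The amide base removes a C3 proton with Me3SiCl already present, so the lactone enolate should be O-silylated before it can expel the C4 silyloxy group, and the ketene acetal C2=C3 (ring oxygen necessarily cis to C4) and the ring (Z)-alkene C7=C8 then form an allyl vinyl ether held inside the nine-membered ring. On warming, this 1,5-diene should undergo the [3,3]-sigmatropic Ireland–Claisen rearrangement, forming C3–C7 (carotenoid C6–C2) and breaking the allylic C9–O1 bond; the closest known reaction is the Ireland–Claisen ring contraction of medium-ring alkenyl lactones to cis-2-alkenylcycloalkanecarboxylic acids. The cyclopentane closes in a transannular sense, the new bond spanning the nine-membered ring so that C3–C4–C5–C6–C7 becomes the five-membered ring, C8 and C9 are extruded as the isopropenyl group and C2 as the carboxyl. The three-atom bridge C4–C5–C6 between the bonding termini allows only a boat-like transition state, which places carboxyl and isopropenyl cis and so fixes carotenoid C6 and C2 relative to each other. Their absolute sense is relayed from the linalool-derived C5, where the bulky silyloxy group should take the exo site, anti to the forming bond and away from the ketene acetal oxygens, leaving methyl on the carboxyl face; this facial choice, together with silylation outrunning β-elimination, is the selectivity the step needs and the less secure part of it. Release of medium-ring strain and formation of the C=O bond make the contraction irreversible.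

Step 11
Reactants: 19 (1R,2R,5R)-5-(tert-butyldimethylsilyloxy)-5-methyl-2-(prop-1-en-2-yl)cyclopentane-1-carboxylic acid
Product: 20 (3aR,6R,6aR)-6-(tert-butyldimethylsilyloxy)-3,3,6-trimethylhexahydro-1H-cyclopenta[c]furan-1-one (cis-fused)
Conditions: TsOH·H2O (10 mol %), CH2Cl2, 25 °C
Reagents that add atoms: none
Why: Acid-catalysed intramolecular hydroacyloxylation (Markovnikov lactonization): protonation of the 1,1-disubstituted alkene gives a tertiary cation that the cis carboxyl captures as a γ-lactone, creating the C1–O bond without a new stereocenter and locking C6 against epimerization.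

Step 12
Reactants: 20 (3aR,6R,6aR)-6-(tert-butyldimethylsilyloxy)-3,3,6-trimethylhexahydro-1H-cyclopenta[c]furan-1-one
Product: 21 (3aR,6R,6aR)-6-(tert-butyldimethylsilyloxy)-3,3,6-trimethylhexahydro-1H-cyclopenta[c]furan-1-ol (anomer mixture)
Conditions: i-Bu2AlH (1.2 equiv), CH2Cl2, −78 °C; aq. potassium sodium tartrate
Reagents that add atoms: none
Why: Partial reduction of the lactone stops at the tetrahedral aluminium hemiacetal at low temperature and gives the lactol on work-up; the anomeric configuration is of no consequence.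

Step 13
Reactants: 21 (3aR,6R,6aR)-6-(tert-butyldimethylsilyloxy)-3,3,6-trimethylhexahydro-1H-cyclopenta[c]furan-1-ol
Product: 23 (3E)-4-[(1R,2R,5R)-5-(tert-butyldimethylsilyloxy)-2-(2-hydroxypropan-2-yl)-5-methylcyclopentyl]but-3-en-2-one, via open-chain hydroxy aldehyde 22 (not isolated)
Conditions: Ph3P=CHC(O)CH3 (2.5 equiv), PhCO2H (cat.), PhMe, 90 °C
Reagents that add atoms: 1-(triphenylphosphoranylidene)propan-2-one, CC(=O)C=P(c1ccccc1)(c1ccccc1)c1ccccc1
Why: Wittig olefination of the lactol through its ring-opened aldehyde with a carbonyl-stabilized ylide should give the (E)-enone under neutral conditions, in which the released tertiary alcohol is a poor Michael donor and enolization at C6 is slow.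

Step 14
Reactants: 23 (3E)-4-[(1R,2R,5R)-5-(tert-butyldimethylsilyloxy)-2-(2-hydroxypropan-2-yl)-5-methylcyclopentyl]but-3-en-2-one
Product: 24 (1E)-1-[(1R,2R,5R)-5-(tert-butyldimethylsilyloxy)-2-(2-hydroxypropan-2-yl)-5-methylcyclopentyl]-3-methylpenta-1,4-dien-3-ol (both C3 epimers)
Conditions: CH2=CHMgBr (3 equiv; enone added to the reagent), THF, −78 → 0 °C; aq. NH4Cl
Reagents that add atoms: vinylmagnesium bromide, C=C[Mg]Br
Why: Grignard 1,2-addition to the ketone, fast at low temperature with the reagent in excess (one equivalent is consumed by the hydroxyl group); the new carbinol center forms without control and is erased in the next step.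

Step 15
Reactants: 24 (1E)-1-[(1R,2R,5R)-5-(tert-butyldimethylsilyloxy)-2-(2-hydroxypropan-2-yl)-5-methylcyclopentyl]-3-methylpenta-1,4-dien-3-ol
Product: 25 [(2E,4E)-5-[(1R,2R,5R)-5-(tert-butyldimethylsilyloxy)-2-(2-hydroxypropan-2-yl)-5-methylcyclopentyl]-3-methylpenta-2,4-dien-1-yl]triphenylphosphonium bromide
Conditions: PPh3·HBr, CH2Cl2/MeOH, 0 → 25 °C; crystallization
Reagents that add atoms: triphenylphosphine hydrobromide, c1ccc(cc1)[PH+](c1ccccc1)c1ccccc1.[Br-]
Why: Allylic transposition with phosphine capture: the mild acid ionizes the doubly allylic tertiary alcohol and PPh3 attacks the unhindered primary terminus of the pentadienyl cation irreversibly, giving the conjugated dienyl phosphonium salt, while any ether formed by the C1 hydroxyl would re-ionize under the same conditions.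

Step 16
Reactants: 26 pseudoionone, (3E,5E)-6,10-dimethylundeca-3,5,9-trien-2-one
Product: 27 (4E,6E)-3,7,11-trimethyldodeca-1,4,6,10-tetraen-3-ol (racemic)
Conditions: CH2=CHMgBr, THF, 0 °C; aq. NH4Cl
Reagents that add atoms: vinylmagnesium bromide, C=C[Mg]Br
Why: Grignard 1,2-addition to the dienone carbonyl; the racemic carbinol center is removed in the next step.

Step 17
Reactants: 27 (4E,6E)-3,7,11-trimethyldodeca-1,4,6,10-tetraen-3-ol
Product: 28 [(2E,4E,6E)-3,7,11-trimethyldodeca-2,4,6,10-tetraen-1-yl]triphenylphosphonium bromide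
Conditions: PPh3·HBr, MeOH, 25 °C; crystallization
Reagents that add atoms: triphenylphosphine hydrobromide, c1ccc(cc1)[PH+](c1ccccc1)c1ccccc1.[Br-]
Why: The same acid-mediated allylic transposition with phosphine capture at the primary terminus gives the conjugated C15 phosphonium salt.

Step 18
Reactants: 28 [(2E,4E,6E)-3,7,11-trimethyldodeca-2,4,6,10-tetraen-1-yl]triphenylphosphonium bromide; 29 (2E,4E,6E)-2,7-dimethylocta-2,4,6-trienedial (C10 dialdehyde)
Product: 31 (2E,4E,6E,8E,10E,12E,14E)-2,7,11,15,19-pentamethylicosa-2,4,6,8,10,12,14,18-octaenal (C25 aldehyde), via ylide 30 (not isolated)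
Conditions: NaOMe, MeOH/CH2Cl2, 0 → 25 °C (29 in threefold excess); then heptane, reflux
Reagents that add atoms: none
Why: Wittig olefination with the dialdehyde in excess should stop at mono-condensation, and the E/Z mixture at the new C11'=C12' bond is equilibrated thermally to the all-E polyenal.

Step 19
Reactants: 25 [(2E,4E)-5-[(1R,2R,5R)-5-(tert-butyldimethylsilyloxy)-2-(2-hydroxypropan-2-yl)-5-methylcyclopentyl]-3-methylpenta-2,4-dien-1-yl]triphenylphosphonium bromide; 31 C25 aldehyde
Product: 33 (all-E,2R,5R,6R)-5-O-(tert-butyldimethylsilyl)-2,6-cyclolycopene-1,5-diol, via ylide 32 (not isolated)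
Conditions: NaOMe, MeOH/CH2Cl2, 25 °C; then EtOH, reflux (Ar, dark)
Reagents that add atoms: none
Why: Wittig olefination joins the two halves at C11=C12; the free tertiary hydroxyl is tolerated, and heating isomerizes Z isomers at the new disubstituted bond to the all-E polyene.

Step 20
Reactants: 33 (all-E,2R,5R,6R)-5-O-(tert-butyldimethylsilyl)-2,6-cyclolycopene-1,5-diol
Product: 34 (all-E,2R,5R,6R)-2,6-cyclolycopene-1,5-diol (CNP0169920.2)
Conditions: Bu4NF, THF, 45 °C (Ar, dark)
Reagents that add atoms: none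
Why: Fluoride-induced desilylation of the tertiary silyl ether; the polyene is stable to basic fluoride and no stereocenter is affected.

**Compound list**

1 | (R)-linalool, (3R)-3,7-dimethylocta-1,6-dien-3-ol | C=C[C@](C)(O)CCC=C(C)C | starting material
2 | (3R)-3-(tert-butyldimethylsilyloxy)-3,7-dimethylocta-1,6-diene | C=C[C@](C)(O[Si](C)(C)C(C)(C)C)CCC=C(C)C | intermediate
3 | 3-[(3R)-3-(tert-butyldimethylsilyloxy)-3-methylpent-4-en-1-yl]-5,5-dimethyl-1,2,4-trioxolane (secondary ozonide) | C=C[C@](C)(O[Si](C)(C)C(C)(C)C)CCC1OOC(C)(C)O1 | intermediate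
4 | (4R)-4-(tert-butyldimethylsilyloxy)-4-methylhex-5-enal | C=C[C@](C)(O[Si](C)(C)C(C)(C)C)CCC=O | intermediate
5 | methyl 2-[bis(2,2,2-trifluoroethoxy)phosphoryl]propanoate | COC(=O)C(C)P(=O)(OCC(F)(F)F)OCC(F)(F)F | starting material
6 | potassium salt of the carbanion of 5 | COC(=O)[C-](C)P(=O)(OCC(F)(F)F)OCC(F)(F)F.[K+] | intermediate
7 | methyl (2Z,6R)-6-(tert-butyldimethylsilyloxy)-2,6-dimethylocta-2,7-dienoate | C=C[C@](C)(O[Si](C)(C)C(C)(C)C)CC/C=C(C)\C(=O)OC | intermediate
8 | (2Z,6R)-6-(tert-butyldimethylsilyloxy)-2,6-dimethylocta-2,7-dien-1-ol | C=C[C@](C)(O[Si](C)(C)C(C)(C)C)CC/C=C(C)\CO | intermediate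
9 | (2Z,6R)-6-(tert-butyldimethylsilyloxy)-2,6-dimethylocta-2,7-dien-1-yl acetate | C=C[C@](C)(O[Si](C)(C)C(C)(C)C)CC/C=C(C)\COC(C)=O | intermediate
10 | (2Z,6S)-8-(9-borabicyclo[3.3.1]nonan-9-yl)-6-(tert-butyldimethylsilyloxy)-2,6-dimethyloct-2-en-1-yl acetate (same spatial arrangement as 9; the descriptor changes because boron ranks below carbon) | B1(CC[C@](C)(O[Si](C)(C)C(C)(C)C)CC/C=C(C)\COC(C)=O)C2CCCC1CCC2 | intermediate
11 | (2Z,6R)-6-(tert-butyldimethylsilyloxy)-8-hydroxy-2,6-dimethyloct-2-en-1-yl acetate | OCC[C@](C)(O[Si](C)(C)C(C)(C)C)CC/C=C(C)\COC(C)=O | intermediate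
12 | (2Z,6R)-6-(tert-butyldimethylsilyloxy)-2,6-dimethyl-8-oxooct-2-en-1-yl acetate | O=CC[C@](C)(O[Si](C)(C)C(C)(C)C)CC/C=C(C)\COC(C)=O | intermediate
13 | (3R,6Z)-8-acetoxy-3-(tert-butyldimethylsilyloxy)-3,7-dimethyloct-6-enoic acid | OC(=O)C[C@](C)(O[Si](C)(C)C(C)(C)C)CC/C=C(C)\COC(C)=O | intermediate
14 | (3R,6Z)-3-(tert-butyldimethylsilyloxy)-8-hydroxy-3,7-dimethyloct-6-enoic acid | OC(=O)C[C@](C)(O[Si](C)(C)C(C)(C)C)CC/C=C(C)\CO | intermediate
15 | (3R,6Z)-3-(tert-butyldimethylsilyloxy)-8-hydroxy-3,7-dimethyloct-6-enoic 2,4,6-trichlorobenzoic anhydride | O=C(OC(=O)C[C@](C)(O[Si](C)(C)C(C)(C)C)CC/C=C(C)\CO)c1c(Cl)cc(Cl)cc1Cl | intermediate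
16 | (4R,7Z)-4-(tert-butyldimethylsilyloxy)-4,8-dimethyloxacyclonon-7-en-2-one | O=C1C[C@](C)(O[Si](C)(C)C(C)(C)C)CC/C=C(C)\CO1 | intermediate
17 | (2E,4R,7Z)-4-(tert-butyldimethylsilyloxy)-4,8-dimethyl-2-(trimethylsilyloxy)oxacyclonona-2,7-diene (ring oxygen cis to C4) | C[Si](C)(C)O/C1=C/[C@](C)(O[Si](C)(C)C(C)(C)C)CC/C=C(C)\CO1 | intermediate
18 | trimethylsilyl (1R,2R,5R)-5-(tert-butyldimethylsilyloxy)-5-methyl-2-(prop-1-en-2-yl)cyclopentane-1-carboxylate | C[Si](C)(C)OC(=O)[C@@H]1[C@H](C(C)=C)CC[C@@]1(C)O[Si](C)(C)C(C)(C)C | intermediate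
19 | (1R,2R,5R)-5-(tert-butyldimethylsilyloxy)-5-methyl-2-(prop-1-en-2-yl)cyclopentane-1-carboxylic acid | OC(=O)[C@@H]1[C@H](C(C)=C)CC[C@@]1(C)O[Si](C)(C)C(C)(C)C | intermediate
20 | (3aR,6R,6aR)-6-(tert-butyldimethylsilyloxy)-3,3,6-trimethylhexahydro-1H-cyclopenta[c]furan-1-one | O=C1OC(C)(C)[C@@H]2CC[C@@](C)(O[Si](C)(C)C(C)(C)C)[C@H]12 | intermediate
21 | (3aR,6R,6aR)-6-(tert-butyldimethylsilyloxy)-3,3,6-trimethylhexahydro-1H-cyclopenta[c]furan-1-ol (both anomers) | OC1OC(C)(C)[C@@H]2CC[C@@](C)(O[Si](C)(C)C(C)(C)C)[C@H]12 | intermediate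
22 | (1R,2R,5R)-5-(tert-butyldimethylsilyloxy)-2-(2-hydroxypropan-2-yl)-5-methylcyclopentane-1-carbaldehyde | O=C[C@@H]1[C@H](C(C)(C)O)CC[C@@]1(C)O[Si](C)(C)C(C)(C)C | intermediate
23 | (3E)-4-[(1R,2R,5R)-5-(tert-butyldimethylsilyloxy)-2-(2-hydroxypropan-2-yl)-5-methylcyclopentyl]but-3-en-2-one | CC(=O)/C=C/[C@@H]1[C@H](C(C)(C)O)CC[C@@]1(C)O[Si](C)(C)C(C)(C)C | intermediate
24 | (1E)-1-[(1R,2R,5R)-5-(tert-butyldimethylsilyloxy)-2-(2-hydroxypropan-2-yl)-5-methylcyclopentyl]-3-methylpenta-1,4-dien-3-ol (both C3 epimers) | C=CC(C)(O)/C=C/[C@@H]1[C@H](C(C)(C)O)CC[C@@]1(C)O[Si](C)(C)C(C)(C)C | intermediate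
25 | [(2E,4E)-5-[(1R,2R,5R)-5-(tert-butyldimethylsilyloxy)-2-(2-hydroxypropan-2-yl)-5-methylcyclopentyl]-3-methylpenta-2,4-dien-1-yl]triphenylphosphonium bromide | [Br-].c1ccccc1[P+](c1ccccc1)(c1ccccc1)C/C=C(C)/C=C/[C@@H]1[C@H](C(C)(C)O)CC[C@@]1(C)O[Si](C)(C)C(C)(C)C | intermediate
26 | pseudoionone, (3E,5E)-6,10-dimethylundeca-3,5,9-trien-2-one | CC(=O)/C=C/C=C(C)/CCC=C(C)C | starting material
27 | (4E,6E)-3,7,11-trimethyldodeca-1,4,6,10-tetraen-3-ol (racemic) | C=CC(C)(O)/C=C/C=C(C)/CCC=C(C)C | intermediate
28 | [(2E,4E,6E)-3,7,11-trimethyldodeca-2,4,6,10-tetraen-1-yl]triphenylphosphonium bromide | CC(C)=CCC/C(C)=C/C=C/C(C)=C/C[P+](c1ccccc1)(c1ccccc1)c1ccccc1.[Br-] | intermediate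
29 | (2E,4E,6E)-2,7-dimethylocta-2,4,6-trienedial | O=C/C(C)=C/C=C/C=C(C)/C=O | starting material
30 | ylide of 28, [(2E,4E,6E)-3,7,11-trimethyldodeca-2,4,6,10-tetraen-1-ylidene]triphenylphosphorane | CC(C)=CCC/C(C)=C/C=C/C(C)=C/C=P(c1ccccc1)(c1ccccc1)c1ccccc1 | intermediate
31 | (2E,4E,6E,8E,10E,12E,14E)-2,7,11,15,19-pentamethylicosa-2,4,6,8,10,12,14,18-octaenal | CC(C)=CCC/C(C)=C/C=C/C(C)=C/C=C/C(C)=C/C=C/C=C(C)/C=O | intermediate
32 | ylide of 25 | c1ccccc1P(c1ccccc1)(c1ccccc1)=C/C=C(C)/C=C/[C@@H]1[C@H](C(C)(C)O)CC[C@@]1(C)O[Si](C)(C)C(C)(C)C | intermediate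
33 | (all-E,2R,5R,6R)-5-O-(tert-butyldimethylsilyl)-2,6-cyclolycopene-1,5-diol | CC(C)=CCC/C(C)=C/C=C/C(C)=C/C=C/C(C)=C/C=C/C=C(C)/C=C/C=C(C)/C=C/[C@@H]1[C@H](C(C)(C)O)CC[C@@]1(C)O[Si](C)(C)C(C)(C)C | intermediate
34 | (all-E,2R,5R,6R)-2,6-cyclolycopene-1,5-diol | CC(C)=CCC/C(C)=C/C=C/C(C)=C/C=C/C(C)=C/C=C/C=C(C)/C=C/C=C(C)/C=C/[C@@H]1[C@H](C(C)(C)O)CC[C@@]1(C)O | target

**Step count and risks**

Total step count: 20. Longest linear sequence: 17 (steps 1–15, 19 and 20); steps 16–18 form the side branch to aldehyde 31.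

Steps most likely to fail:

1. Step 10. Two processes threaten it. The lithium enolate may expel silanolate (β-elimination) before it is silylated. The boat may also discriminate poorly between methyl and silyloxy on C5, which would erode the configuration of C2 and C6, since C5 is the only source of chirality. The fallback replaces the lithium enolate and substrate control by soft, reagent-controlled enolization. It sets out from lactone 16. Treatment with a C2-symmetric 2-bromo-1,3-bis{[3,5-bis(trifluoromethyl)phenyl]sulfonyl}-4,5-diphenyl-1,3,2-diazaborolidine and Et3N in CH2Cl2 at −78 °C would give the boron ketene acetal F1 without a free enolate. The enantiomer of the reagent that reinforces the substrate bias is used, drawn here as (4R,5R). On warming, F1 would undergo the same ring contraction under the additional facial control of the chiral ligand set, giving the acyloxyborane F2. Aqueous work-up hydrolyses F2, and the fallback comes back to the route at acid 19.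

2. Step 9. Intermolecular acylation to the diolide and oligomers may outrun closure of the strained nine-membered ring, and the activated β-silyloxy acyl group may suffer elimination. The fallback closes the ring at the alkyl–oxygen bond by carboxylate alkylation instead of acyl activation. It sets out from allylic alcohol 8. MsCl, LiCl and 2,4,6-collidine in DMF would give the allylic chloride (3R,6Z)-3-(tert-butyldimethylsilyloxy)-8-chloro-3,7-dimethylocta-1,6-diene F3. Hydroboration of the vinyl group with 9-BBN-H and perborate oxidation would give the alcohol (3R,6Z)-3-(tert-butyldimethylsilyloxy)-8-chloro-3,7-dimethyloct-6-en-1-ol F4. TEMPO/PhI(OAc)2 oxidation would give the acid (3R,6Z)-3-(tert-butyldimethylsilyloxy)-8-chloro-3,7-dimethyloct-6-enoic acid F5. Slow addition of F5 to Cs2CO3 in DMF at 40 °C under high dilution would displace the primary allylic chloride intramolecularly, and the fallback comes back to the route at lactone 16.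

3. Step 13. The tertiary hydroxyl set free on ring opening may add to the new enone (5-exo oxa-Michael addition), either here or as its magnesium alkoxide in step 14, and the open aldehyde may epimerize at C6. The fallback avoids an enone altogether by bringing in C8–C11 as one C5 unit. It sets out from lactol 21. Horner–Wadsworth–Emmons olefination with ethyl (2E)-4-(diethoxyphosphoryl)-3-methylbut-2-enoate and LiN(SiMe3)2 (2.2 equiv) in THF, −78 → 0 °C, would give the dienoate ethyl (2E,4E)-5-[(1R,2R,5R)-5-(tert-butyldimethylsilyloxy)-2-(2-hydroxypropan-2-yl)-5-methylcyclopentyl]-3-methylpenta-2,4-dienoate F6, in which C7 is only the remote terminus of a dienoate. Reduction with i-Bu2AlH would give the dienol (2E,4E)-5-[(1R,2R,5R)-5-(tert-butyldimethylsilyloxy)-2-(2-hydroxypropan-2-yl)-5-methylcyclopentyl]-3-methylpenta-2,4-dien-1-ol F7. PPh3·HBr would convert F7 into the phosphonium salt, and the fallback comes back to the route at compound 25.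

**Further compounds**

F1 | step 10 | boron ketene acetal of lactone 16 carrying the (4R,5R)-1,3-bis{[3,5-bis(trifluoromethyl)phenyl]sulfonyl}-4,5-diphenyl-1,3,2-diazaborolidin-2-yl group on the enolate oxygen | C[C@@]1(O[Si](C)(C)C(C)(C)C)CC/C=C(C)\COC(OB2N(S(=O)(=O)c3cc(cc(c3)C(F)(F)F)C(F)(F)F)[C@H](c3ccccc3)[C@@H](c3ccccc3)N2S(=O)(=O)c2cc(cc(c2)C(F)(F)F)C(F)(F)F)=C1
F2 | step 10 | acyloxyborane of acid 19 carrying the same diazaborolidin-2-yl group on the carboxyl oxygen | O=C(OB1N(S(=O)(=O)c2cc(cc(c2)C(F)(F)F)C(F)(F)F)[C@H](c2ccccc2)[C@@H](c2ccccc2)N1S(=O)(=O)c1cc(cc(c1)C(F)(F)F)C(F)(F)F)[C@@H]1[C@H](C(C)=C)CC[C@@]1(C)O[Si](C)(C)C(C)(C)C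
F3 | step 9 | (3R,6Z)-3-(tert-butyldimethylsilyloxy)-8-chloro-3,7-dimethylocta-1,6-diene | C=C[C@](C)(O[Si](C)(C)C(C)(C)C)CC/C=C(C)\CCl
F4 | step 9 | (3R,6Z)-3-(tert-butyldimethylsilyloxy)-8-chloro-3,7-dimethyloct-6-en-1-ol | OCC[C@](C)(O[Si](C)(C)C(C)(C)C)CC/C=C(C)\CCl
F5 | step 9 | (3R,6Z)-3-(tert-butyldimethylsilyloxy)-8-chloro-3,7-dimethyloct-6-enoic acid | OC(=O)C[C@](C)(O[Si](C)(C)C(C)(C)C)CC/C=C(C)\CCl
F6 | step 13 | ethyl (2E,4E)-5-[(1R,2R,5R)-5-(tert-butyldimethylsilyloxy)-2-(2-hydroxypropan-2-yl)-5-methylcyclopentyl]-3-methylpenta-2,4-dienoate | CCOC(=O)/C=C(C)/C=C/[C@@H]1[C@H](C(C)(C)O)CC[C@@]1(C)O[Si](C)(C)C(C)(C)C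
F7 | step 13 | (2E,4E)-5-[(1R,2R,5R)-5-(tert-butyldimethylsilyloxy)-2-(2-hydroxypropan-2-yl)-5-methylcyclopentyl]-3-methylpenta-2,4-dien-1-ol | OC/C=C(C)/C=C/[C@@H]1[C@H](C(C)(C)O)CC[C@@]1(C)O[Si](C)(C)C(C)(C)C
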